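(All runs are calculated with constants of no real substance; scatter was added.)

Between 41 min and 79 min the blue run makes product at 1.29 mM/min, but between 79 min and 150 min it makes it more slowly, at 0.338 mM/min. I want to know where this fading ends, and I can ask that without knowing why it fades.

| flask | starting material | time |
|---|---|---|
| blue | 300 mM |  |
| teal | 900 mM |  |
| violet | 300 mM | 600 min |

| blue run: time / min | blue run: [product] / mM | teal run: time / min | teal run: [product] / mM |
|---|---|---|---|
| 6.0 | 20 | 6.0 | 40 |
| 11 | 33 | 11 | 68 |
| 22 | 53 | 22 | 126 |
| 41 | 93 | 41 | 215 |
| 79 | 142 | 79 | 357 |
| 150 | 166 | 150 | 477 |

(standard deviation of a reading: 3 mM)

- apparent order in [starting material] of the starting rate, round the charge of the blue run (the rate where two percent of its starting material have turned into product) (one fixed amount of product, the same in the runs compared)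
- product in the violet run at 600 min, as a share of the starting material charged

- Overall: starting material -> product.
- Constant volume, constant temperature.
- What is held in complexes is read along with the free species.
- An order is taken over about fifteen percent of the charge, up and down.

I freeze one thing: I assume that the late rate of the blue run shrinks by the same factor in each equal stretch of time, as in a first-order decay. Each mean rate belongs to the middle of its interval, and these middles lie 54.5 min apart. The logarithm of the ratio of the two rates, divided by that gap, gives a fade constant of 0.0246 /min. Carrying the second rate forward to the last reading and dividing by the fade constant gives what is still to come, 5.75 mM. Added to the last reading and divided by the charge, this gives the end share, the part of the charge that stands as product once the rate has faded out: 57.3 %. This is a reading, and it carries the scatter of the readings.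

The violet run repeats the blue charge at the same temperature, so I carry the share over. The time from 150 min to 600 min is 11.1 times the fade lifetime, so the fading is over by then. The forecast is slightly higher than my share: it gives 58 % and an order of 0.7, holding that “violet should sit at equilibrium”.

The simulation gives an order of 0.73 and 56.1 % for the violet run, against my share of 57.3 %.

    2 starting material ⇌ substrate dimer, settled at all times (2.170 /M)
    starting material → product (0.01272 /min)
    starting material → product (0.004854 /min)
    starting material → decomposed substrate (0.01374 /min)

The violet run stops short of its charge because starting material also goes to decomposed substrate: with that reaction taken away, the run gives >99.9 % instead of 56.1 %. In the teal run the same first-order steps out of starting material act, and their constants send 56.1 % of what reacts to product, so the teal end stands at 505 mM, and the 450 mM that the teal run holds at 128 min is already 89.1 % of that end.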